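# Kanzonol I by conjunctive cross-coupling on a vinylboronate linchpin

## Analysis of the target

Kanzonol I (22) is a (3R)-isoflavan: a chroman (benzo ring A fused to the dihydropyran ring C: O1, C2, C3, C4, C4a, C8a) carries the aryl ring B at C3. A 2,2-dimethyl-2H-pyran (ring D) is fused to ring B through the C2' oxygen and C3', and C4' bears a free phenol. Ring A is substituted everywhere except C8: methoxy groups at C5 and C7 flank the prenyl group at C6, and C4a lies between the methoxy-bearing C5 and the oxygen-bearing C8a. The only stereocentre is C3, a tertiary benzylic carbon with no heteroatom and no neighbouring stereocentre, so it must be set by a reagent or catalyst; once formed it is not easily epimerised. The sensitive groups are the trisubstituted prenyl alkene, the styrene-like double bond of ring D, the free phenol and the very electron-rich ring A, which rules out hydrogenation, strong acid and electrophilic oxidants late in the route. The difficulty is to create an isolated benzylic stereocentre without asymmetric hydrogenation and to attach carbon to the hindered C4a. The strategy rests on C3 and C4, which form a two-carbon bridge between C1' of ring B and C4a of ring A, exactly what a vinyl group becomes when two aryl groups are added across it; C3 also carries C2, and boron can hold the place of C2 during that addition.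

## Retrosynthetic reasoning

**O1–C2.** Kanzonol I (22) is opened at the ether bond O1–C2 to the phenol-alcohol 20. Cutting here, and not at O1–C8a, avoids an aryl C–O coupling on the crowded ring A and makes a primary carbon the electrophile. The forward reaction is a Mitsunobu closure through 21 in which C3 is only a bystander. Compound 20 comes from the bis-silyl ether 19 by fluoride cleavage; the phenols stay silylated until then because free phenols would quench the organometallic steps.

**C2–C3.** The hydroxymethyl carbon of 19 is removed next: 19 comes from the primary boronate 18 by oxidation of the C–B bond, and 18 from the secondary benzylic boronate 16 by one-carbon homologation through the ate complex 17. A carbon migrating from boron to a one-carbon carbenoid keeps its configuration, so a boron atom on C3 is a faithful placeholder for C2. The configuration of the target can therefore be fixed at the C–B stage.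

**C3–C1' and C4–C4a (key disconnection).** Boronate 16 is cut at both bonds to its former vinyl carbons, giving the vinylboron ate complex 15 and the ring-A aryl bromide 6. Complex 15 in turn comes from the ring-B aryllithium 14 and vinylboronic acid pinacol ester 13. Both cuts are aryl–C(sp3) bonds on the same two-carbon unit, so the three pieces are simple and achiral, and ring D and the full ring-A substitution are already in place. The roles are fixed by mechanism: the group on boron migrates to the carbon that keeps boron (C3), so ring B must be the nucleophile and ring A the electrophile. The forward reaction has to select one face of the vinyl group.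

**Ring-B fragment.** Aryllithium 14 comes from the bromochromene 12 by bromine–lithium exchange. Ring D of 12 is cut back to the aryl propargyl ether 10, the forward reaction being a Claisen rearrangement through 11. The bromine of 10 blocks one ortho position, so the rearrangement can only go to the carbon between the two oxygens, and the same bromine later becomes the lithium. Ether 10 comes from phenol 8 and the propargylic chloride 9, and 8 from 4-bromoresorcinol (7) by monosilylation of the less hindered hydroxyl.

**Ring-A fragment.** Bromide 6 comes from the prenyl arene 5 by ring bromination. Compound 5 is symmetric, its two free positions are equivalent, and no regiochemical choice arises. The prenyl group of 5 is attached by metalation of silyl ether 2 between its methoxy groups (aryllithium 4) and allylation with prenyl bromide (3). Compound 2 is the silyl ether of 3,5-dimethoxyphenol (1).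

## Alternatives that were turned down

Alternative 1: ring B built by benzannulation on a finished chroman. Here ring B is disconnected completely. The enantioenriched chroman diazo ketone A2 is irradiated to trigger a Wolff rearrangement to a vinylketene. The ketene adds to the siloxyalkyne A3, and four-electron ring opening followed by six-electron ring closure gives the resorcinol monosilyl ether A1.

- For it: the C3 stereocentre would be set early on a simple substrate by mature asymmetric methods. The two ring-B oxygens emerge already differentiated, with the free C2' phenol ready for ring-D annulation. No hindered cross-coupling is needed. On these points it is stronger than the chosen route.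
- Against it: A2 needs a long linear synthesis from a chiral chroman building block. Its stereocentre is the vinylogous alpha position of an enone and is exposed to epimerisation during base-mediated diazo transfer. The ketene could also add to the prenyl alkene. Ring D must still be added to A1 in two or three further steps.
- Comparison: the chosen route offers convergence instead. It makes two skeletal bonds and the stereocentre in one step, from fragments three steps from commercial materials, with ring D already present.

Alternative 2: pterocarpan by oxyarylation, then reductive opening. The disconnection is C3–C1' plus a temporary C4–O2' bond. The ring-A chromene A5 and the iodophenol A6 would be joined under palladium catalysis with a chiral bis(phosphine) and a halide-scavenging base. The aryl group adds to C3 and the phenol oxygen to C4, giving the cis-fused pterocarpan A4. Reductive cleavage of the benzylic C4–O bond would give the isoflavan A7.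

- For it: the partners are short to make, the regiochemistry and the cis fusion are inherent, and no organolithium chemistry is needed. It is at least as convergent as the chosen route.
- Against it: enantiocontrol in the carbopalladation of an electron-rich chromene is poorly developed. The benzylic C–O cleavage cannot use hydrogenolysis because of the two alkenes, and must also spare the acetal protecting group. Ring D has to be built on A7 afterwards, followed by an acidic deprotection next to a chromene.
- Comparison: the chosen route relies on a better-precedented source of asymmetry and needs fewer steps after the key step.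

Alternative 3: three-component coumarin assembly. Ring C is disconnected into an aryne, a one-carbon unit and an arylacetate. The aryne from silyl triflate A9 inserts into the carbonyl group of the formamide A10, forming O1–C8a and C4–C4a. The resulting amino quinone methide condenses with the enolate of arylacetate A11 to give the 3-arylcoumarin A8.

- For it: in bond count it is stronger than the chosen route. Ring C is closed and C2 is installed in one operation, and the methoxy group next to the aryne should direct the insertion correctly.
- Against it: A9 is a pentasubstituted arene that needs several steps. A8 is achiral and at the wrong oxidation level. Its C3=C4 bond must be reduced enantioselectively in the presence of the prenyl and ring-D alkenes. The reduced lactone has an acidic, benzylic C3–H that can epimerise until the carbonyl is removed. Lactone reduction, ring closure and deprotection then follow.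
- Comparison: the chosen route sets C3 at a non-epimerisable C–B centre in the same step that assembles the skeleton, and needs no reduction near the sensitive alkenes.

Key step: step 7

Assumption: the ring-B phenol is carried as its triisopropylsilyl ether and the ring-A phenol as its tert-butyldimethylsilyl ether; both are spectators in the key step and both fall to fluoride.

Assumption: the (Sp,Sp) ligand named in step 7 is taken as the antipode that leads to (R)-16; the sense is to be confirmed on a simple aryl/aryl model coupling, and the (Rp,Rp) antipode is used if the model shows the opposite sense.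

## Route

Step 1
Reactants: 1 3,5-dimethoxyphenol
Product: 2 tert-butyl(3,5-dimethoxyphenoxy)dimethylsilane
Conditions: TBSCl (1.1 equiv), imidazole (2 equiv), DMF, 0 °C → rt
Reagents that add atoms: tert-butyldimethylsilyl chloride (TBSCl), C[Si](C)(Cl)C(C)(C)C
Why: Imidazole-promoted silylation of a phenol; the bulky, weakly coordinating silyloxy group masks the future O1 and steers the next metalation away from its own ortho positions.

Step 2
Reactants: 2 tert-butyl(3,5-dimethoxyphenoxy)dimethylsilane; 3 prenyl bromide (1-bromo-3-methylbut-2-ene)
Product: 5 tert-butyl[3,5-dimethoxy-4-(3-methylbut-2-en-1-yl)phenoxy]dimethylsilane, via aryllithium 4 (not isolated)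
Conditions: n-BuLi (1.1 equiv), TMEDA, THF, 0 °C; then CuBr·SMe2 (10 mol%), 3, −78 °C → rt
Reagents that add atoms: none
Why: Directed ortho-metalation: the carbon between the two methoxy groups is the most acidic and best chelated site, while the positions next to the bulky silyloxy group are disfavoured; copper-catalysed allylic substitution at the primary carbon of 3 then gives the linear prenyl arene.

Step 3
Reactants: 5 tert-butyl[3,5-dimethoxy-4-(3-methylbut-2-en-1-yl)phenoxy]dimethylsilane
Product: 6 [2-bromo-3,5-dimethoxy-4-(3-methylbut-2-en-1-yl)phenoxy](tert-butyl)dimethylsilane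
Conditions: NBS (1.0 equiv), CH2Cl2, −78 → 0 °C, dark
Reagents that add atoms: N-bromosuccinimide (NBS), O=C1CCC(=O)N1Br
Why: Electrophilic aromatic bromination of a phloroglucinol-type triether; the two free ring positions are equivalent by symmetry and each is ortho or para to three oxygen substituents, so one equivalent of NBS at low temperature should brominate the ring faster than it attacks the trisubstituted alkene and should give one regioisomer.

Step 4
Reactants: 7 4-bromoresorcinol
Product: 8 2-bromo-5-(triisopropylsilyloxy)phenol
Conditions: TIPSCl (1.0 equiv), imidazole (2 equiv), CH2Cl2, −20 → 0 °C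
Reagents that add atoms: triisopropylsilyl chloride (TIPSCl), CC(C)[Si](Cl)(C(C)C)C(C)C
Why: Sterically controlled monosilylation; the hydroxyl next to bromine is hindered and less nucleophilic, so the bulky silyl chloride should take the remote hydroxyl, which is the future C4' oxygen.

Step 5
Reactants: 8 2-bromo-5-(triisopropylsilyloxy)phenol; 9 3-chloro-3-methylbut-1-yne
Product: 10 {4-bromo-3-[(2-methylbut-3-yn-2-yl)oxy]phenoxy}triisopropylsilane
Conditions: 9 (1.5 equiv), DBU (1.5 equiv), CuCl2 (1 mol%), MeCN, 0 °C
Reagents that add atoms: none
Why: Copper-catalysed O-propargylation of a phenol with a tertiary propargylic chloride, the standard entry to aryl 1,1-dimethylpropargyl ethers; only the hydroxyl next to bromine is free, so the ether is placed on the future C2' oxygen.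

Step 6
Reactants: 10 {4-bromo-3-[(2-methylbut-3-yn-2-yl)oxy]phenoxy}triisopropylsilane
Product: 12 8-bromo-2,2-dimethyl-5-(triisopropylsilyloxy)-2H-chromene, via allenylphenol 11 (not isolated)
Conditions: o-xylene, 140 °C
Reagents that add atoms: none
Why: Aromatic propargyl Claisen rearrangement: the [3,3] shift can end productively only at the unsubstituted ortho carbon because the other bears bromine; allenylphenol 11 then undergoes a 1,5-hydrogen shift and oxa-six-electron electrocyclisation, so ring D is fused at C2'–C3' with bromine left on the future C1'.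

Step 7
Reactants: 12 8-bromo-2,2-dimethyl-5-(triisopropylsilyloxy)-2H-chromene; 13 vinylboronic acid pinacol ester; 6 [2-bromo-3,5-dimethoxy-4-(3-methylbut-2-en-1-yl)phenoxy](tert-butyl)dimethylsilane
Product: 16 tert-butyl{2-[(2R)-2-[2,2-dimethyl-5-(triisopropylsilyloxy)-2H-chromen-8-yl]-2-(4,4,5,5-tetramethyl-1,3,2-dioxaborolan-2-yl)ethyl]-3,5-dimethoxy-4-(3-methylbut-2-en-1-yl)phenoxy}dimethylsilane, via chromenyllithium 14 (not isolated), via vinylboron ate complex 15 (not isolated)
Conditions: 12, t-BuLi (2.0 equiv), Et2O, −78 °C; 13, −78 °C → rt; solvent changed to THF; 6, Pd(OAc)2 (3 mol%), (Sp,Sp)-1,1'-bis(diphenylphosphino)-2,2'-bis[(R)-α-(dimethylamino)benzyl]ferrocene (3.6 mol%), KOTf (3 equiv), 60 °C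
Reagents that add atoms: none
Why: Bromine–lithium exchange on 12 gives aryllithium 14, which adds to the boron of 13 to form the four-coordinate vinylboronate 15. Zerovalent palladium, formed from Pd(OAc)2 and the bis(phosphine), inserts into the C–Br bond of 6, and KOTf removes bromide (including the LiBr from the exchange) so that a cationic aryl complex of divalent palladium binds the vinyl group of 15 as a π-acid. This binding triggers the 1,2-shift of the chromenyl group from boron to the adjacent carbon (future C3), anti to palladium, and the resulting palladium-bound CH2 (future C4) reductively eliminates with the ring-A aryl group to form C4–C4a and return zerovalent palladium. The closest known reaction type is the enantioselective palladium-catalysed conjunctive cross-coupling of vinylboron ate complexes with aryl triflates and bromides. No ring closes in this step; it makes the two skeletal bonds C3–C1' and C4–C4a. The C3 stereocentre is controlled by the chiral ferrocene ligand, which decides the face of the vinyl group that palladium occupies while the aryl group arrives on the opposite face. The step needs migration of the aryl group and not of a pinacol oxygen (secured by the high migratory aptitude of the electron-rich aryl group), metallate shift in preference to direct transmetalation (secured by the wide-bite-angle ligand and the halide scavenger), and reaction at the vinyl group of 15 and not at the prenyl or ring-D alkenes (secured by the much higher nucleophilicity of the ate-complex alkene).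

Step 8
Reactants: 16 tert-butyl{2-[(2R)-2-[2,2-dimethyl-5-(triisopropylsilyloxy)-2H-chromen-8-yl]-2-(4,4,5,5-tetramethyl-1,3,2-dioxaborolan-2-yl)ethyl]-3,5-dimethoxy-4-(3-methylbut-2-en-1-yl)phenoxy}dimethylsilane
Product: 18 tert-butyl{2-[(2R)-2-[2,2-dimethyl-5-(triisopropylsilyloxy)-2H-chromen-8-yl]-3-(4,4,5,5-tetramethyl-1,3,2-dioxaborolan-2-yl)propyl]-3,5-dimethoxy-4-(3-methylbut-2-en-1-yl)phenoxy}dimethylsilane, via chloromethyl boron ate complex 17 (not isolated)
Conditions: BrCH2Cl (3 equiv), n-BuLi (2.5 equiv), THF, −78 °C → rt
Reagents that add atoms: bromochloromethane (BrCH2Cl), ClCBr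
Why: Matteson homologation: n-BuLi converts BrCH2Cl by bromine–lithium exchange into chloromethyllithium in the presence of 16, the carbenoid adds to boron to give 17, and on warming the benzylic carbon migrates to the CH2 carbon with loss of chloride; the migrating carbon keeps its configuration, so CH2B takes the place of boron at C3 and C2 is installed.

Step 9
Reactants: 18 tert-butyl{2-[(2R)-2-[2,2-dimethyl-5-(triisopropylsilyloxy)-2H-chromen-8-yl]-3-(4,4,5,5-tetramethyl-1,3,2-dioxaborolan-2-yl)propyl]-3,5-dimethoxy-4-(3-methylbut-2-en-1-yl)phenoxy}dimethylsilane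
Product: 19 (2R)-3-[6-(tert-butyldimethylsilyloxy)-2,4-dimethoxy-3-(3-methylbut-2-en-1-yl)phenyl]-2-[2,2-dimethyl-5-(triisopropylsilyloxy)-2H-chromen-8-yl]propan-1-ol
Conditions: NaBO3·4H2O (5 equiv), THF–H2O (1:1), rt
Reagents that add atoms: sodium perborate tetrahydrate, [Na+].[O-]OB=O.O.O.O.O
Why: Oxidation of a primary alkylboronate by 1,2-shift from boron to oxygen in the peroxyborate adduct; the stereocentre is one carbon away and untouched, and perborate is mild enough to leave the prenyl and ring-D alkenes alone.

Step 10
Reactants: 19 (2R)-3-[6-(tert-butyldimethylsilyloxy)-2,4-dimethoxy-3-(3-methylbut-2-en-1-yl)phenyl]-2-[2,2-dimethyl-5-(triisopropylsilyloxy)-2H-chromen-8-yl]propan-1-ol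
Product: 20 8-{(2R)-1-hydroxy-3-[6-hydroxy-2,4-dimethoxy-3-(3-methylbut-2-en-1-yl)phenyl]propan-2-yl}-2,2-dimethyl-2H-chromen-5-ol
Conditions: Bu4NF (2.5 equiv), AcOH (2.5 equiv), THF, 0 °C → rt
Reagents that add atoms: none
Why: Fluoride cleavage of both aryl silyl ethers, driven by the strength of the Si–F bond; acetic acid buffers the phenoxides so that the electron-rich bisphenol is not held under basic, oxidation-prone conditions.

Step 11
Reactants: 20 8-{(2R)-1-hydroxy-3-[6-hydroxy-2,4-dimethoxy-3-(3-methylbut-2-en-1-yl)phenyl]propan-2-yl}-2,2-dimethyl-2H-chromen-5-ol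
Product: 22 Kanzonol I: 8-[(3R)-5,7-dimethoxy-6-(3-methylbut-2-en-1-yl)-3,4-dihydro-2H-chromen-3-yl]-2,2-dimethyl-2H-chromen-5-ol, via alkoxyphosphonium phenoxide 21 (not isolated)
Conditions: PPh3 (1.5 equiv), DIAD (1.5 equiv), THF (0.01 M), 0 °C → rt
Reagents that add atoms: none
Why: Intramolecular Mitsunobu etherification: the primary alcohol is activated as its alkoxyphosphonium ion and displaced by the ortho-placed ring-A phenoxide in a 6-exo-tet closure that forms O1–C2; C3 is not a reacting centre and keeps its configuration, and the ring-B phenol cannot reach the activated carbon and at high dilution should remain free.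

## Compound list

1 | 3,5-dimethoxyphenol | COc1cc(O)cc(OC)c1 | starting material
2 | tert-butyl(3,5-dimethoxyphenoxy)dimethylsilane | COc1cc(O[Si](C)(C)C(C)(C)C)cc(OC)c1 | intermediate
3 | prenyl bromide (1-bromo-3-methylbut-2-ene) | CC(C)=CCBr | starting material
4 | [4-(tert-butyldimethylsilyloxy)-2,6-dimethoxyphenyl]lithium | [Li]c1c(OC)cc(O[Si](C)(C)C(C)(C)C)cc1OC | intermediate (not isolated)
5 | tert-butyl[3,5-dimethoxy-4-(3-methylbut-2-en-1-yl)phenoxy]dimethylsilane | COc1cc(O[Si](C)(C)C(C)(C)C)cc(OC)c1CC=C(C)C | intermediate
6 | [2-bromo-3,5-dimethoxy-4-(3-methylbut-2-en-1-yl)phenoxy](tert-butyl)dimethylsilane | COc1cc(O[Si](C)(C)C(C)(C)C)c(Br)c(OC)c1CC=C(C)C | intermediate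
7 | 4-bromoresorcinol (4-bromobenzene-1,3-diol) | Oc1ccc(Br)c(O)c1 | starting material
8 | 2-bromo-5-(triisopropylsilyloxy)phenol | Oc1cc(O[Si](C(C)C)(C(C)C)C(C)C)ccc1Br | intermediate
9 | 3-chloro-3-methylbut-1-yne | CC(C)(Cl)C#C | starting material
10 | {4-bromo-3-[(2-methylbut-3-yn-2-yl)oxy]phenoxy}triisopropylsilane | C#CC(C)(C)Oc1cc(O[Si](C(C)C)(C(C)C)C(C)C)ccc1Br | intermediate
11 | 6-bromo-2-(3-methylbuta-1,2-dien-1-yl)-3-(triisopropylsilyloxy)phenol | CC(C)=C=Cc1c(O)c(Br)ccc1O[Si](C(C)C)(C(C)C)C(C)C | intermediate (not isolated)
12 | 8-bromo-2,2-dimethyl-5-(triisopropylsilyloxy)-2H-chromene | CC1(C)C=Cc2c(O[Si](C(C)C)(C(C)C)C(C)C)ccc(Br)c2O1 | intermediate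
13 | vinylboronic acid pinacol ester (2-ethenyl-4,4,5,5-tetramethyl-1,3,2-dioxaborolane) | C=CB1OC(C)(C)C(C)(C)O1 | starting material
14 | [2,2-dimethyl-5-(triisopropylsilyloxy)-2H-chromen-8-yl]lithium | [Li]c1ccc(O[Si](C(C)C)(C(C)C)C(C)C)c2c1OC(C)(C)C=C2 | intermediate (not isolated)
15 | lithium ethenyl[2,2-dimethyl-5-(triisopropylsilyloxy)-2H-chromen-8-yl](pinacolato)borate | [Li+].C=C[B-]1(OC(C)(C)C(C)(C)O1)c1ccc(O[Si](C(C)C)(C(C)C)C(C)C)c2c1OC(C)(C)C=C2 | intermediate (not isolated)
16 | tert-butyl{2-[(2R)-2-[2,2-dimethyl-5-(triisopropylsilyloxy)-2H-chromen-8-yl]-2-(4,4,5,5-tetramethyl-1,3,2-dioxaborolan-2-yl)ethyl]-3,5-dimethoxy-4-(3-methylbut-2-en-1-yl)phenoxy}dimethylsilane | COc1cc(O[Si](C)(C)C(C)(C)C)c(c(OC)c1CC=C(C)C)C[C@H](c1ccc(O[Si](C(C)C)(C(C)C)C(C)C)c3c1OC(C)(C)C=C3)B1OC(C)(C)C(C)(C)O1 | intermediate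
17 | lithium (chloromethyl){(1R)-2-[6-(tert-butyldimethylsilyloxy)-2,4-dimethoxy-3-(3-methylbut-2-en-1-yl)phenyl]-1-[2,2-dimethyl-5-(triisopropylsilyloxy)-2H-chromen-8-yl]ethyl}(pinacolato)borate | COc1cc(O[Si](C)(C)C(C)(C)C)c(c(OC)c1CC=C(C)C)C[C@H](c1ccc(O[Si](C(C)C)(C(C)C)C(C)C)c3c1OC(C)(C)C=C3)[B-]1(CCl)OC(C)(C)C(C)(C)O1.[Li+] | intermediate (not isolated)
18 | tert-butyl{2-[(2R)-2-[2,2-dimethyl-5-(triisopropylsilyloxy)-2H-chromen-8-yl]-3-(4,4,5,5-tetramethyl-1,3,2-dioxaborolan-2-yl)propyl]-3,5-dimethoxy-4-(3-methylbut-2-en-1-yl)phenoxy}dimethylsilane | COc1cc(O[Si](C)(C)C(C)(C)C)c(c(OC)c1CC=C(C)C)C[C@H](c1ccc(O[Si](C(C)C)(C(C)C)C(C)C)c3c1OC(C)(C)C=C3)CB1OC(C)(C)C(C)(C)O1 | intermediate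
19 | (2R)-3-[6-(tert-butyldimethylsilyloxy)-2,4-dimethoxy-3-(3-methylbut-2-en-1-yl)phenyl]-2-[2,2-dimethyl-5-(triisopropylsilyloxy)-2H-chromen-8-yl]propan-1-ol | COc1cc(O[Si](C)(C)C(C)(C)C)c(c(OC)c1CC=C(C)C)C[C@H](c1ccc(O[Si](C(C)C)(C(C)C)C(C)C)c3c1OC(C)(C)C=C3)CO | intermediate
20 | 8-{(2R)-1-hydroxy-3-[6-hydroxy-2,4-dimethoxy-3-(3-methylbut-2-en-1-yl)phenyl]propan-2-yl}-2,2-dimethyl-2H-chromen-5-ol | COc1cc(O)c(c(OC)c1CC=C(C)C)C[C@H](c1ccc(O)c3c1OC(C)(C)C=C3)CO | intermediate
21 | {(2R)-3-[2,4-dimethoxy-3-(3-methylbut-2-en-1-yl)-6-oxidophenyl]-2-(5-hydroxy-2,2-dimethyl-2H-chromen-8-yl)propoxy}triphenylphosphonium | COc1cc([O-])c(c(OC)c1CC=C(C)C)C[C@H](c1ccc(O)c3c1OC(C)(C)C=C3)CO[P+](c1ccccc1)(c1ccccc1)c1ccccc1 | intermediate (not isolated)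
22 | Kanzonol I, 8-[(3R)-5,7-dimethoxy-6-(3-methylbut-2-en-1-yl)-3,4-dihydro-2H-chromen-3-yl]-2,2-dimethyl-2H-chromen-5-ol | COc1cc2c(c(OC)c1CC=C(C)C)C[C@H](c1ccc(O)c3c1OC(C)(C)C=C3)CO2 | target

## Step count and risk

Total step count: 11 (steps 1–3 for the ring-A fragment, steps 4–6 for the ring-B fragment, steps 7–11 in common). Longest linear sequence: 8 steps (1–3 then 7–11, or 4–6 then 7–11).

**Step 7 (key step).** The most likely failure is slow oxidative addition and slow alkene binding at the doubly ortho-substituted ring-A bromide. Direct transmetalation of 15 (biaryl or styrene formation), β-hydride elimination after the shift, or protodeboronation could then compete, and facial selectivity could erode with so crowded an aryl group on palladium. Small adjustments come first: more triflate scavenger or a higher catalyst loading.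

The fallback reaches 16 by lithiation–borylation instead; it sets out from 6 and 12 and returns at 16. From 6, Stille vinylation (tributyl(vinyl)stannane, Pd(PPh3)4, toluene, 100 °C) would give the styrene tert-butyl[2-ethenyl-3,5-dimethoxy-4-(3-methylbut-2-en-1-yl)phenoxy]dimethylsilane F1. Hydroboration of its vinyl group with 9-BBN and NaBO3 oxidation would give 2-[6-(tert-butyldimethylsilyloxy)-2,4-dimethoxy-3-(3-methylbut-2-en-1-yl)phenyl]ethan-1-ol F2. N,N-Diisopropylcarbamoyl chloride and Et3N would convert it to 2-[6-(tert-butyldimethylsilyloxy)-2,4-dimethoxy-3-(3-methylbut-2-en-1-yl)phenyl]ethyl N,N-diisopropylcarbamate F3. From 12, bromine–lithium exchange to 14 and trapping with 2-isopropoxy-4,4,5,5-tetramethyl-1,3,2-dioxaborolane would give 2-[2,2-dimethyl-5-(triisopropylsilyloxy)-2H-chromen-8-yl]-4,4,5,5-tetramethyl-1,3,2-dioxaborolane F4. Deprotonation of F3 with s-BuLi and (−)-sparteine in Et2O at −78 °C, addition of F4 and warming would give 16. Borylation of the lithiated carbamate goes with retention and the aryl 1,2-shift with inversion, which by the usual course should lead to the (R)-boronate.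

**Step 3.** NBS may attack the trisubstituted prenyl alkene (bromonium formation or allylic bromination), or the ring may be brominated twice, because both sites are electron-rich. The fallback carries a less nucleophilic allyl group through the bromination; it sets out from 2 (through aryllithium 4) and returns at 6. Allylation of 4 with allyl bromide would give (4-allyl-3,5-dimethoxyphenoxy)(tert-butyl)dimethylsilane F5. NBS would brominate its ring to (4-allyl-2-bromo-3,5-dimethoxyphenoxy)(tert-butyl)dimethylsilane F6. Cross-metathesis with 2-methylbut-2-ene and the second-generation Grubbs catalyst would then convert the allyl group into the prenyl group of 6.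

**Step 4.** Regioselectivity of the monosilylation may be incomplete, or bis-silylation may occur, because the two hydroxyls differ only in their surroundings. The fallback inverts the order and relies on acidity; it sets out from 7 and returns at 10. With one equivalent of DBU, the more acidic, bromine-flanked hydroxyl of 7 should be the phenoxide that reacts with 9 under CuCl2 catalysis, giving 4-bromo-3-[(2-methylbut-3-yn-2-yl)oxy]phenol F7. Silylation of the remaining hydroxyl with TIPSCl and imidazole then gives 10.

**Step 11.** Intermolecular etherification by the ring-B phenol, elimination from the alkoxyphosphonium ion towards the benzylic C3–H, or air oxidation of the electron-rich bisphenol 20 during handling could lower the efficiency. The fallback closes ring C by sulfonate displacement without isolating 20; it sets out from 19 and returns at 22. MsCl and Et3N would convert 19 into (2R)-3-[6-(tert-butyldimethylsilyloxy)-2,4-dimethoxy-3-(3-methylbut-2-en-1-yl)phenyl]-2-[2,2-dimethyl-5-(triisopropylsilyloxy)-2H-chromen-8-yl]propyl methanesulfonate F8. Bu4NF in dilute THF would then free both phenoxides. The ring-A phenoxide displaces the mesylate intramolecularly as soon as it forms, and protonation on work-up gives 22.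

## Further compounds

F1 | step 7 | tert-butyl[2-ethenyl-3,5-dimethoxy-4-(3-methylbut-2-en-1-yl)phenoxy]dimethylsilane | COc1cc(O[Si](C)(C)C(C)(C)C)c(C=C)c(OC)c1CC=C(C)C
F2 | step 7 | 2-[6-(tert-butyldimethylsilyloxy)-2,4-dimethoxy-3-(3-methylbut-2-en-1-yl)phenyl]ethan-1-ol | COc1cc(O[Si](C)(C)C(C)(C)C)c(CCO)c(OC)c1CC=C(C)C
F3 | step 7 | 2-[6-(tert-butyldimethylsilyloxy)-2,4-dimethoxy-3-(3-methylbut-2-en-1-yl)phenyl]ethyl N,N-diisopropylcarbamate | COc1cc(O[Si](C)(C)C(C)(C)C)c(CCOC(=O)N(C(C)C)C(C)C)c(OC)c1CC=C(C)C
F4 | step 7 | 2-[2,2-dimethyl-5-(triisopropylsilyloxy)-2H-chromen-8-yl]-4,4,5,5-tetramethyl-1,3,2-dioxaborolane | CC1(C)C=Cc2c(O[Si](C(C)C)(C(C)C)C(C)C)ccc(B3OC(C)(C)C(C)(C)O3)c2O1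
F5 | step 3 | (4-allyl-3,5-dimethoxyphenoxy)(tert-butyl)dimethylsilane | COc1cc(O[Si](C)(C)C(C)(C)C)cc(OC)c1CC=C
F6 | step 3 | (4-allyl-2-bromo-3,5-dimethoxyphenoxy)(tert-butyl)dimethylsilane | COc1cc(O[Si](C)(C)C(C)(C)C)c(Br)c(OC)c1CC=C
F7 | step 4 | 4-bromo-3-[(2-methylbut-3-yn-2-yl)oxy]phenol | C#CC(C)(C)Oc1cc(O)ccc1Br
F8 | step 11 | (2R)-3-[6-(tert-butyldimethylsilyloxy)-2,4-dimethoxy-3-(3-methylbut-2-en-1-yl)phenyl]-2-[2,2-dimethyl-5-(triisopropylsilyloxy)-2H-chromen-8-yl]propyl methanesulfonate | COc1cc(O[Si](C)(C)C(C)(C)C)c(c(OC)c1CC=C(C)C)C[C@H](c1ccc(O[Si](C(C)C)(C(C)C)C(C)C)c3c1OC(C)(C)C=C3)COS(C)(=O)=O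
A1 | alternative 1 | 2-[(3R)-5,7-dimethoxy-6-(3-methylbut-2-en-1-yl)-3,4-dihydro-2H-chromen-3-yl]-5-(triisopropylsilyloxy)phenol | COc1cc2c(c(OC)c1CC=C(C)C)C[C@H](c1ccc(O[Si](C(C)C)(C(C)C)C(C)C)cc1O)CO2
A2 | alternative 1 | (3E)-1-diazo-4-[(3R)-5,7-dimethoxy-6-(3-methylbut-2-en-1-yl)-3,4-dihydro-2H-chromen-3-yl]but-3-en-2-one | COc1cc2c(c(OC)c1CC=C(C)C)C[C@H](/C=C/C(=O)C=[N+]=[N-])CO2
A3 | alternative 1 | (triisopropylsiloxy)ethyne | C#CO[Si](C(C)C)(C(C)C)C(C)C
A4 | alternative 2 | (6aR,11aR)-1,3-dimethoxy-9-(methoxymethoxy)-2-(3-methylbut-2-en-1-yl)pterocarpan | COc1cc2c(c(OC)c1CC=C(C)C)[C@@H]3Oc4cc(OCOC)ccc4[C@@H]3CO2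
A5 | alternative 2 | 5,7-dimethoxy-6-(3-methylbut-2-en-1-yl)-2H-chromene | COc1cc2c(c(OC)c1CC=C(C)C)C=CCO2
A6 | alternative 2 | 2-iodo-5-(methoxymethoxy)phenol | COCOc1ccc(I)c(O)c1
A7 | alternative 2 | 2-[(3R)-5,7-dimethoxy-6-(3-methylbut-2-en-1-yl)-3,4-dihydro-2H-chromen-3-yl]-5-(methoxymethoxy)phenol | COc1cc2c(c(OC)c1CC=C(C)C)C[C@H](c1ccc(OCOC)cc1O)CO2
A8 | alternative 3 | 3-[5-(methoxymethoxy)-2,2-dimethyl-2H-chromen-8-yl]-5,7-dimethoxy-6-(3-methylbut-2-en-1-yl)-2H-chromen-2-one | COc1cc2c(c(OC)c1CC=C(C)C)C=C(c1ccc(OCOC)c3c1OC(C)(C)C=C3)C(=O)O2
A9 | alternative 3 | 3,5-dimethoxy-4-(3-methylbut-2-en-1-yl)-2-(trimethylsilyl)phenyl trifluoromethanesulfonate | COc1cc(OS(=O)(=O)C(F)(F)F)c([Si](C)(C)C)c(OC)c1CC=C(C)C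
A10 | alternative 3 | N,N-dimethylformamide | CN(C)C=O
A11 | alternative 3 | methyl 2-[5-(methoxymethoxy)-2,2-dimethyl-2H-chromen-8-yl]acetate | COC(=O)Cc1ccc(OCOC)c2c1OC(C)(C)C=C2
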